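## Retrosynthet­ic overview

1. 28 comes from 27 by global O-debenzylation. The only methyl ether is bought in with 5-methoxyresorcinol, so no late selective methylation or demethylation is needed.
2. The pyranone of the luteolin half (unit B) is formed last, by I2/DMSO closure of 2'-hydroxychalcone 25. Chalcone 25 comes from a Claisen–Schmidt aldol condensation of acetophenone 22 with aldehyde 23 (key C–C bond). Only the phenol para to the inter-flavone bond is free, which enforces the 6-linkage.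
3. The acetyl of 22 comes from formylation, methyl addition and oxidation on the symmetric 4-allyloxy-2,6-dibenzyloxyphenyl ring of 17, followed by deallylation.
4. The pyranone of the genkwanin half (unit A) is formed first, by crossed Claisen C-acylation of deoxybenzoin 11 with aroyl chloride 13 and cyclodehydration.
5. 11 comes from aryllithium 8 and arylacetaldehyde 5. The inter-flavone C–C bond is the aryl–CHO bond of 2,4,6-trihydroxybenzaldehyde 1.

Assumption: the SMILES holds no stereocentre and no descriptor for the 3,6'-biaryl axis, so no absolute configuration has to be set. From 19 onward the compounds are racemic about that hindered axis.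

## Route

Step 1
Reactants: 1 2,4,6-trihydroxybenzaldehyde
Product: 2 4-(allyloxy)-2,6-dihydroxybenzaldehyde
Conditions: allyl bromide (1.05 equiv), KHCO3 (1.2 equiv), DMF, 40 °C
Reagents that add atoms: allyl bromide C=CCBr
Why: Williamson etherification; the 4-OH is the most acidic phenol and the only one not hydrogen-bonded to the formyl group, so the weak base ionises and alkylates it selectively.

Step 2
Reactants: 2 4-(allyloxy)-2,6-dihydroxybenzaldehyde
Product: 3 4-(allyloxy)-2,6-bis(benzyloxy)benzaldehyde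
Conditions: BnBr (2.6 equiv), K2CO3 (3 equiv), DMF, 60 °C
Reagents that add atoms: benzyl bromide BrCc1ccccc1
Why: Williamson etherification with stronger base and heat alkylates both chelated ortho phenols, giving a symmetric ring whose para oxygen alone carries an orthogonal group.

Step 3
Reactants: 3 4-(allyloxy)-2,6-bis(benzyloxy)benzaldehyde
Product: 4 5-(allyloxy)-1,3-bis(benzyloxy)-2-(2-methoxyethenyl)benzene (E/Z mixture)
Conditions: MeOCH2PPh3Cl (1.6 equiv), KOtBu (1.5 equiv), THF, 0 °C to rt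
Reagents that add atoms: (methoxymethyl)triphenylphosphonium chloride COC[P+](c1ccccc1)(c1ccccc1)c1ccccc1.[Cl-]
Why: Wittig olefination with the small methoxymethylidene ylide works on 2,6-dialkoxybenzaldehydes; the alkene geometry is irrelevant, and keeping the base below the salt avoids allyl isomerisation.

Step 4
Reactants: 4 5-(allyloxy)-1,3-bis(benzyloxy)-2-(2-methoxyethenyl)benzene
Product: 5 2-[4-(allyloxy)-2,6-bis(benzyloxy)phenyl]acetaldehyde
Conditions: 2 M HCl (cat.), THF–H2O, 45 °C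
Reagents that add atoms: water O
Why: Acid-catalysed enol ether hydrolysis completes the one-carbon homologation and leaves the benzyl and allyl aryl ethers untouched.

Step 5
Reactants: 6 5-methoxyresorcinol
Product: 7 1-methoxy-3,5-bis(methoxymethoxy)benzene
Conditions: NaH (2.3 equiv), MOMCl (2.3 equiv), DMF, 0 °C to rt
Reagents that add atoms: chloromethyl methyl ether COCCl
Why: O-alkylation of both phenoxides installs two acetal groups that protect the phenols and serve as strong directing groups for lithiation.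

Step 6
Reactants: 7 1-methoxy-3,5-bis(methoxymethoxy)benzene; 5 2-[4-(allyloxy)-2,6-bis(benzyloxy)phenyl]acetaldehyde
Product: 9 (±)-2-[4-(allyloxy)-2,6-bis(benzyloxy)phenyl]-1-[4-methoxy-2,6-bis(methoxymethoxy)phenyl]ethanol, via aryllithium 8 (not isolated)
Conditions: n-BuLi (1.05 equiv), THF, 0 °C, 1 h; 5, −78 °C; H2O quench
Reagents that add atoms: none
Why: Directed ortho-metalation takes place at the carbon flanked by both OMOM groups, and 1,2-addition of the chelated aryllithium at −78 °C outruns enolisation; the carbinol centre forms racemic and is erased in step 7.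

Step 7
Reactants: 9 (±)-2-[4-(allyloxy)-2,6-bis(benzyloxy)phenyl]-1-[4-methoxy-2,6-bis(methoxymethoxy)phenyl]ethanol
Product: 10 2-[4-(allyloxy)-2,6-bis(benzyloxy)phenyl]-1-[4-methoxy-2,6-bis(methoxymethoxy)phenyl]ethanone
Conditions: Dess–Martin periodinane (1.3 equiv), pyridine (5 equiv), CH2Cl2, 0 °C to rt
Reagents that add atoms: none
Why: Dess–Martin oxidation is mild and neutral, and the pyridine buffer prevents acid-induced dehydration of the electron-rich carbinol to a stilbene.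

Step 8
Reactants: 10 2-[4-(allyloxy)-2,6-bis(benzyloxy)phenyl]-1-[4-methoxy-2,6-bis(methoxymethoxy)phenyl]ethanone
Product: 11 2-[4-(allyloxy)-2,6-bis(benzyloxy)phenyl]-1-(2,6-dihydroxy-4-methoxyphenyl)ethanone
Conditions: conc. HCl (cat.), MeOH–THF, 50 °C
Reagents that add atoms: none
Why: Acid-catalysed acetal exchange removes both MOM groups ortho to the ketone, while methyl, benzyl and allyl ethers are inert to dilute acid.

Step 9
Reactants: 12 4-(benzyloxy)benzoic acid
Product: 13 4-(benzyloxy)benzoyl chloride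
Conditions: (COCl)2 (1.3 equiv), DMF (cat.), CH2Cl2, 0 °C to rt
Reagents that add atoms: oxalyl chloride O=C(Cl)C(=O)Cl
Why: DMF-catalysed acid chloride formation gives only gaseous side products, so the fresh acylating agent is used after evaporation.

Step 10
Reactants: 11 2-[4-(allyloxy)-2,6-bis(benzyloxy)phenyl]-1-(2,6-dihydroxy-4-methoxyphenyl)ethanone; 13 4-(benzyloxy)benzoyl chloride
Product: 15 2-[4-(allyloxy)-2,6-bis(benzyloxy)phenyl]-1-[4-(benzyloxy)phenyl]-3-(2,6-dihydroxy-4-methoxyphenyl)propane-1,3-dione, via trilithium enolate 14 (not isolated)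
Conditions: LiN(SiMe3)2 (4.5 equiv), THF, −78 to −10 °C; 13 (1.1 equiv), −78 °C to rt; 1 M HCl quench
Reagents that add atoms: none
Why: Crossed Claisen-type C-acylation of the benzylic ketone enolate, in which any O-aroylated material is funnelled to the same diketone by Baker–Venkataraman acyl shift under the excess base; the new methine centre is labile and lost in step 11.

Step 11
Reactants: 15 2-[4-(allyloxy)-2,6-bis(benzyloxy)phenyl]-1-[4-(benzyloxy)phenyl]-3-(2,6-dihydroxy-4-methoxyphenyl)propane-1,3-dione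
Product: 16 3-[4-(allyloxy)-2,6-bis(benzyloxy)phenyl]-2-[4-(benzyloxy)phenyl]-5-hydroxy-7-methoxy-4H-chromen-4-one
Conditions: conc. HCl (cat.), MeOH–THF, 60 °C
Reagents that add atoms: none
Why: Cyclodehydration (hemiketal formation, then loss of water) gives the conjugated chromone, and since the two phenols of 15 are equivalent only one product can form.

Step 12
Reactants: 16 3-[4-(allyloxy)-2,6-bis(benzyloxy)phenyl]-2-[4-(benzyloxy)phenyl]-5-hydroxy-7-methoxy-4H-chromen-4-one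
Product: 17 3-[4-(allyloxy)-2,6-bis(benzyloxy)phenyl]-5-(benzyloxy)-2-[4-(benzyloxy)phenyl]-7-methoxy-4H-chromen-4-one
Conditions: BnBr (1.5 equiv), K2CO3 (2 equiv), DMF, 70 °C
Reagents that add atoms: benzyl bromide BrCc1ccccc1
Why: Williamson etherification under forcing conditions masks the chelated 5-OH ahead of the Grignard, oxidation and iodine steps.

Step 13
Reactants: 17 3-[4-(allyloxy)-2,6-bis(benzyloxy)phenyl]-5-(benzyloxy)-2-[4-(benzyloxy)phenyl]-7-methoxy-4H-chromen-4-one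
Product: 19 3-[4-(allyloxy)-2,6-bis(benzyloxy)-3-formylphenyl]-5-(benzyloxy)-2-[4-(benzyloxy)phenyl]-7-methoxy-4H-chromen-4-one, via iminium chloride 18 (not isolated)
Conditions: POCl3 (3 equiv), DMF, 0 to 60 °C; then H2O
Reagents that add atoms: N,N-dimethylformamide CN(C)C=O; water O
Why: Vilsmeier–Haack formylation attacks the only ring with three alkoxy donors and no acceptor; its two open positions are equivalent and the first formyl group shuts down a second attack.

Step 14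
Reactants: 19 3-[4-(allyloxy)-2,6-bis(benzyloxy)-3-formylphenyl]-5-(benzyloxy)-2-[4-(benzyloxy)phenyl]-7-methoxy-4H-chromen-4-one
Product: 20 3-[4-(allyloxy)-2,6-bis(benzyloxy)-3-(1-hydroxyethyl)phenyl]-5-(benzyloxy)-2-[4-(benzyloxy)phenyl]-7-methoxy-4H-chromen-4-one (diastereomer mixture)
Conditions: MeMgBr (1.5 equiv), THF, −78 to −40 °C; H2O quench
Reagents that add atoms: methylmagnesium bromide C[Mg]Br
Why: Grignard 1,2-addition is chemoselective because the aldehyde is far more electrophilic than the shielded vinylogous-ester carbonyl of the 2,3-diarylchromone; the carbinol centre is not controlled and is erased in step 15.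

Step 15
Reactants: 20 3-[4-(allyloxy)-2,6-bis(benzyloxy)-3-(1-hydroxyethyl)phenyl]-5-(benzyloxy)-2-[4-(benzyloxy)phenyl]-7-methoxy-4H-chromen-4-one
Product: 21 3-[3-acetyl-4-(allyloxy)-2,6-bis(benzyloxy)phenyl]-5-(benzyloxy)-2-[4-(benzyloxy)phenyl]-7-methoxy-4H-chromen-4-one
Conditions: Dess–Martin periodinane (1.3 equiv), pyridine (5 equiv), CH2Cl2, rt
Reagents that add atoms: none
Why: Dess–Martin oxidation converts the hindered benzylic alcohol to the methyl ketone without touching ethers, alkene or chromone.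

Step 16
Reactants: 21 3-[3-acetyl-4-(allyloxy)-2,6-bis(benzyloxy)phenyl]-5-(benzyloxy)-2-[4-(benzyloxy)phenyl]-7-methoxy-4H-chromen-4-one
Product: 22 3-[3-acetyl-2,6-bis(benzyloxy)-4-hydroxyphenyl]-5-(benzyloxy)-2-[4-(benzyloxy)phenyl]-7-methoxy-4H-chromen-4-one
Conditions: Pd(PPh3)4 (5 mol %), morpholine (10 equiv), THF, rt
Reagents that add atoms: none
Why: Tsuji–Trost deallylation; zerovalent palladium ionises only the allyl aryl ether and morpholine traps the allyl fragment, freeing the single phenol needed for ring closure.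

Step 17
Reactants: 22 3-[3-acetyl-2,6-bis(benzyloxy)-4-hydroxyphenyl]-5-(benzyloxy)-2-[4-(benzyloxy)phenyl]-7-methoxy-4H-chromen-4-one; 23 3,4-bis(benzyloxy)benzaldehyde
Product: 25 3-{2,6-bis(benzyloxy)-3-[(E)-3-(3,4-bis(benzyloxy)phenyl)prop-2-enoyl]-4-hydroxyphenyl}-5-(benzyloxy)-2-[4-(benzyloxy)phenyl]-7-methoxy-4H-chromen-4-one, via aldol adduct 24 (not isolated)
Conditions: 23 (1.3 equiv), 50% aq KOH, EtOH–THF, rt, 48 h
Reagents that add atoms: none
Why: Claisen–Schmidt aldol condensation; the methyl ketone enolate adds to the non-enolisable aldehyde and E1cB loss of water gives the thermodynamic E-enone, while the hindered tetrasubstituted chromone of unit A resists hydroxide at rt.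

Step 18
Reactants: 25 3-{2,6-bis(benzyloxy)-3-[(E)-3-(3,4-bis(benzyloxy)phenyl)prop-2-enoyl]-4-hydroxyphenyl}-5-(benzyloxy)-2-[4-(benzyloxy)phenyl]-7-methoxy-4H-chromen-4-one
Product: 27 5,5',7'-tris(benzyloxy)-2-[4-(benzyloxy)phenyl]-2'-[3,4-bis(benzyloxy)phenyl]-7-methoxy-4H,4'H-[3,6'-bichromene]-4,4'-dione, via flavanone 26 (not isolated)
Conditions: I2 (10 mol %), DMSO, 120 °C
Reagents that add atoms: none
Why: Oxa-Michael closure through the only free phenol, then iodine-catalysed dehydrogenation with DMSO as terminal oxidant, can give only the 6-linked flavone because the oxygen next to the inter-flavone bond stays benzylated.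

Step 19
Reactants: 27 5,5',7'-tris(benzyloxy)-2-[4-(benzyloxy)phenyl]-2'-[3,4-bis(benzyloxy)phenyl]-7-methoxy-4H,4'H-[3,6'-bichromene]-4,4'-dione
Product: 28 2'-(3,4-dihydroxyphenyl)-5,5',7'-trihydroxy-2-(4-hydroxyphenyl)-7-methoxy-4H,4'H-[3,6'-bichromene]-4,4'-dione (CNP0200311.0)
Conditions: H2 (1 atm), 10% Pd/C, THF–MeOH, rt
Reagents that add atoms: none
Why: Catalytic hydrogenolysis cleaves all six benzyl ethers under neutral conditions, which spares the methyl ether and the flavone double bonds and excludes acid-induced Wessely–Moser scrambling.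

## Compound list

1 | 2,4,6-trihydroxybenzaldehyde | O=Cc1c(O)cc(O)cc1O | starting material
2 | 4-(allyloxy)-2,6-dihydroxybenzaldehyde | C=CCOc1cc(O)c(C=O)c(O)c1 | intermediate
3 | 4-(allyloxy)-2,6-bis(benzyloxy)benzaldehyde | C=CCOc1cc(OCc2ccccc2)c(C=O)c(OCc2ccccc2)c1 | intermediate
4 | 5-(allyloxy)-1,3-bis(benzyloxy)-2-(2-methoxyethenyl)benzene, E/Z mixture | C=CCOc1cc(OCc2ccccc2)c(C=COC)c(OCc2ccccc2)c1 | intermediate
5 | 2-[4-(allyloxy)-2,6-bis(benzyloxy)phenyl]acetaldehyde | C=CCOc1cc(OCc2ccccc2)c(CC=O)c(OCc2ccccc2)c1 | intermediate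
6 | 5-methoxyresorcinol | COc1cc(O)cc(O)c1 | starting material
7 | 1-methoxy-3,5-bis(methoxymethoxy)benzene | COCOc1cc(OC)cc(OCOC)c1 | intermediate
8 | [4-methoxy-2,6-bis(methoxymethoxy)phenyl]lithium | [Li]c1c(OCOC)cc(OC)cc1OCOC | intermediate
9 | (±)-2-[4-(allyloxy)-2,6-bis(benzyloxy)phenyl]-1-[4-methoxy-2,6-bis(methoxymethoxy)phenyl]ethanol | C=CCOc1cc(OCc2ccccc2)c(CC(O)c2c(OCOC)cc(OC)cc2OCOC)c(OCc2ccccc2)c1 | intermediate
10 | 2-[4-(allyloxy)-2,6-bis(benzyloxy)phenyl]-1-[4-methoxy-2,6-bis(methoxymethoxy)phenyl]ethanone | C=CCOc1cc(OCc2ccccc2)c(CC(=O)c2c(OCOC)cc(OC)cc2OCOC)c(OCc2ccccc2)c1 | intermediate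
11 | 2-[4-(allyloxy)-2,6-bis(benzyloxy)phenyl]-1-(2,6-dihydroxy-4-methoxyphenyl)ethanone | C=CCOc1cc(OCc2ccccc2)c(CC(=O)c2c(O)cc(OC)cc2O)c(OCc2ccccc2)c1 | intermediate
12 | 4-(benzyloxy)benzoic acid | O=C(O)c1ccc(OCc2ccccc2)cc1 | starting material
13 | 4-(benzyloxy)benzoyl chloride | O=C(Cl)c1ccc(OCc2ccccc2)cc1 | intermediate
14 | trilithium salt of 11 (ketone enolate plus both phenoxides) | C=CCOc1cc(OCc2ccccc2)c(C=C(O[Li])c2c(O[Li])cc(OC)cc2O[Li])c(OCc2ccccc2)c1 | intermediate
15 | 2-[4-(allyloxy)-2,6-bis(benzyloxy)phenyl]-1-[4-(benzyloxy)phenyl]-3-(2,6-dihydroxy-4-methoxyphenyl)propane-1,3-dione (racemic, labile centre) | C=CCOc1cc(OCc2ccccc2)c(C(C(=O)c2ccc(OCc3ccccc3)cc2)C(=O)c2c(O)cc(OC)cc2O)c(OCc2ccccc2)c1 | intermediate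
16 | 3-[4-(allyloxy)-2,6-bis(benzyloxy)phenyl]-2-[4-(benzyloxy)phenyl]-5-hydroxy-7-methoxy-4H-chromen-4-one | COc1cc(O)c2c(=O)c(-c3c(OCc4ccccc4)cc(OCC=C)cc3OCc3ccccc3)c(-c3ccc(OCc4ccccc4)cc3)oc2c1 | intermediate
17 | 3-[4-(allyloxy)-2,6-bis(benzyloxy)phenyl]-5-(benzyloxy)-2-[4-(benzyloxy)phenyl]-7-methoxy-4H-chromen-4-one | COc1cc(OCc2ccccc2)c2c(=O)c(-c3c(OCc4ccccc4)cc(OCC=C)cc3OCc3ccccc3)c(-c3ccc(OCc4ccccc4)cc3)oc2c1 | intermediate
18 | dimethyliminium chloride of aldehyde 19 (aryl-CH=NMe2 cation, chloride) | COc1cc(OCc2ccccc2)c2c(=O)c(-c3c(OCc4ccccc4)cc(OCC=C)c(C=[N+](C)C)c3OCc3ccccc3)c(-c3ccc(OCc4ccccc4)cc3)oc2c1.[Cl-] | intermediate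
19 | 3-[4-(allyloxy)-2,6-bis(benzyloxy)-3-formylphenyl]-5-(benzyloxy)-2-[4-(benzyloxy)phenyl]-7-methoxy-4H-chromen-4-one | COc1cc(OCc2ccccc2)c2c(=O)c(-c3c(OCc4ccccc4)cc(OCC=C)c(C=O)c3OCc3ccccc3)c(-c3ccc(OCc4ccccc4)cc3)oc2c1 | intermediate
20 | 3-[4-(allyloxy)-2,6-bis(benzyloxy)-3-(1-hydroxyethyl)phenyl]-5-(benzyloxy)-2-[4-(benzyloxy)phenyl]-7-methoxy-4H-chromen-4-one, diastereomer mixture | COc1cc(OCc2ccccc2)c2c(=O)c(-c3c(OCc4ccccc4)cc(OCC=C)c(C(C)O)c3OCc3ccccc3)c(-c3ccc(OCc4ccccc4)cc3)oc2c1 | intermediate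
21 | 3-[3-acetyl-4-(allyloxy)-2,6-bis(benzyloxy)phenyl]-5-(benzyloxy)-2-[4-(benzyloxy)phenyl]-7-methoxy-4H-chromen-4-one | COc1cc(OCc2ccccc2)c2c(=O)c(-c3c(OCc4ccccc4)cc(OCC=C)c(C(C)=O)c3OCc3ccccc3)c(-c3ccc(OCc4ccccc4)cc3)oc2c1 | intermediate
22 | 3-[3-acetyl-2,6-bis(benzyloxy)-4-hydroxyphenyl]-5-(benzyloxy)-2-[4-(benzyloxy)phenyl]-7-methoxy-4H-chromen-4-one | COc1cc(OCc2ccccc2)c2c(=O)c(-c3c(OCc4ccccc4)cc(O)c(C(C)=O)c3OCc3ccccc3)c(-c3ccc(OCc4ccccc4)cc3)oc2c1 | intermediate
23 | 3,4-bis(benzyloxy)benzaldehyde | O=Cc1ccc(OCc2ccccc2)c(OCc2ccccc2)c1 | starting material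
24 | beta-hydroxy ketone (aldol adduct of 22 and 23), stereoisomer mixture | COc1cc(OCc2ccccc2)c2c(=O)c(-c3c(OCc4ccccc4)cc(O)c(C(=O)CC(O)c4ccc(OCc5ccccc5)c(OCc5ccccc5)c4)c3OCc3ccccc3)c(-c3ccc(OCc4ccccc4)cc3)oc2c1 | intermediate
25 | 3-{2,6-bis(benzyloxy)-3-[(E)-3-(3,4-bis(benzyloxy)phenyl)prop-2-enoyl]-4-hydroxyphenyl}-5-(benzyloxy)-2-[4-(benzyloxy)phenyl]-7-methoxy-4H-chromen-4-one | COc1cc(OCc2ccccc2)c2c(=O)c(-c3c(OCc4ccccc4)cc(O)c(C(=O)/C=C/c4ccc(OCc5ccccc5)c(OCc5ccccc5)c4)c3OCc3ccccc3)c(-c3ccc(OCc4ccccc4)cc3)oc2c1 | intermediate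
26 | 2',3'-dihydro derivative of 27 (flavanone of unit B), stereoisomer mixture | COc1cc(OCc2ccccc2)c2c(=O)c(-c3c(OCc4ccccc4)cc4OC(c5ccc(OCc6ccccc6)c(OCc6ccccc6)c5)CC(=O)c4c3OCc3ccccc3)c(-c3ccc(OCc4ccccc4)cc3)oc2c1 | intermediate
27 | 5,5',7'-tris(benzyloxy)-2-[4-(benzyloxy)phenyl]-2'-[3,4-bis(benzyloxy)phenyl]-7-methoxy-4H,4'H-[3,6'-bichromene]-4,4'-dione | COc1cc(OCc2ccccc2)c2c(=O)c(-c3c(OCc4ccccc4)cc4oc(-c5ccc(OCc6ccccc6)c(OCc6ccccc6)c5)cc(=O)c4c3OCc3ccccc3)c(-c3ccc(OCc4ccccc4)cc3)oc2c1 | intermediate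
28 | 2'-(3,4-dihydroxyphenyl)-5,5',7'-trihydroxy-2-(4-hydroxyphenyl)-7-methoxy-4H,4'H-[3,6'-bichromene]-4,4'-dione | COc1cc(O)c2c(=O)c(-c3c(O)cc4oc(-c5ccc(O)c(O)c5)cc(=O)c4c3O)c(-c3ccc(O)cc3)oc2c1 | target

## Step count and risks

Total steps: 19. Longest linear sequence: 17 (steps 1–4, 6–8, 10–19). Steps 5 and 9 are side branches.

**Step 6.** The basic aryllithium may enolise arylacetaldehyde 5, and carbinol 9 dehydrates easily. The fallback sets out from 5 and comes back at 10.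
- Pinnick oxidation (NaClO2, NaH2PO4, large excess of 2-methyl-2-butene, t-BuOH–H2O) gives 2-[4-(allyloxy)-2,6-bis(benzyloxy)phenyl]acetic acid F1.
- Activation with 1,1'-carbonyldiimidazole and treatment with MeNHOMe·HCl gives 2-[4-(allyloxy)-2,6-bis(benzyloxy)phenyl]-N-methoxy-N-methylacetamide F2.
- Acyl substitution of this less acidic, chelating electrophile by aryllithium 8 at −78 °C delivers ketone 10 directly, so carbinol 9 and step 7 are bypassed.

**Step 10.** C-acylation at a carbon that bears a 2,6-disubstituted aryl group may stall for steric reasons. The fallback sets out from 11 and comes back at 16.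
- Piperidine-catalysed aldol condensation of 11 with purchased 4-(benzyloxy)benzaldehyde in refluxing EtOH uses a smaller sp2 electrophile. Spontaneous oxa-Michael closure then gives 3-[4-(allyloxy)-2,6-bis(benzyloxy)phenyl]-2-[4-(benzyloxy)phenyl]-5-hydroxy-7-methoxychroman-4-one F3 (racemic cis/trans mixture).
- Dehydrogenation of F3 with DDQ in refluxing dioxane gives chromone 16, so diketone 15 and step 11 are bypassed.

**Step 17.** The flanked acetophenone may condense slowly, and long exposure to hydroxide may open the chromone of unit A. The fallback sets out from 22 and comes back at 27.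
- Deprotonation with LiN(SiMe3)2 (3.5 equiv, THF, −78 °C) and acylation with 3,4-bis(benzyloxy)benzoyl chloride gives 1-[3,4-bis(benzyloxy)phenyl]-3-{2,4-bis(benzyloxy)-3-[5-(benzyloxy)-2-(4-(benzyloxy)phenyl)-7-methoxy-4-oxo-4H-chromen-3-yl]-6-hydroxyphenyl}propane-1,3-dione F4.
- Cyclodehydration of F4 (conc. HCl cat., MeOH–THF, 60 °C) through the same single free phenol gives 27. No hydroxide and no oxidation step are needed, and steps 17 and 18 are bypassed.

## Further compounds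

F1 | step 6 | 2-[4-(allyloxy)-2,6-bis(benzyloxy)phenyl]acetic acid | C=CCOc1cc(OCc2ccccc2)c(CC(=O)O)c(OCc2ccccc2)c1
F2 | step 6 | 2-[4-(allyloxy)-2,6-bis(benzyloxy)phenyl]-N-methoxy-N-methylacetamide | C=CCOc1cc(OCc2ccccc2)c(CC(=O)N(C)OC)c(OCc2ccccc2)c1
F3 | step 10 | 3-[4-(allyloxy)-2,6-bis(benzyloxy)phenyl]-2-[4-(benzyloxy)phenyl]-5-hydroxy-7-methoxychroman-4-one (racemic cis/trans mixture) | COc1cc(O)c2C(=O)C(c3c(OCc4ccccc4)cc(OCC=C)cc3OCc3ccccc3)C(c3ccc(OCc4ccccc4)cc3)Oc2c1
F4 | step 17 | 1-[3,4-bis(benzyloxy)phenyl]-3-{2,4-bis(benzyloxy)-3-[5-(benzyloxy)-2-(4-(benzyloxy)phenyl)-7-methoxy-4-oxo-4H-chromen-3-yl]-6-hydroxyphenyl}propane-1,3-dione | COc1cc(OCc2ccccc2)c2c(=O)c(-c3c(OCc4ccccc4)cc(O)c(C(=O)CC(=O)c4ccc(OCc5ccccc5)c(OCc5ccccc5)c4)c3OCc3ccccc3)c(-c3ccc(OCc4ccccc4)cc3)oc2c1
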